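I have no rate constants for this two-phase flask, but I have two earlier runs, so I treat the late decline of [target] the way I would treat any decay.

| setting | south-east | north-west | flask |
|---|---|---|---|
| substrate | 1.1 M | 1.8 M | 0.80 M |
| reagent in the second phase | 1.3 equiv | 1.3 equiv | 1.30 equiv |
| protic impurity | 0.080 M | 0.080 M | 0.0800 M |
| remark | run made earlier | run made earlier |  |
| time |  |  | 6.0 h |
| volume of the second phase over the first |  |  | 1.0 |

| run | time / h | target / % |
|---|---|---|
| south-east | 0.833 | 5.9 |
| south-east | 1.50 | 8.4 |
| south-east | 2.50 | 8.0 |
| south-east | 3.00 | 7.5 |
| south-east | 4.00 | 5.6 |
| south-east | 5.00 | 5.1 |
| north-west | 0.417 | 2.3 |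
| north-west | 0.667 | 5.4 |
| north-west | 1.00 | 8.0 |
| north-west | 2.00 | 9.8 |
| north-west | 3.00 | 7.6 |
| north-west | 5.00 | 2.7 |

(standard deviation of a reading: 0.5 percentage points)

- in the second phase: reagent in the second phase; everything else is in the first
- charges count per volume of the first phase; a concentration in a rate is the amount of a species over the volume of its own phase; every rate counts per litre of the first phase
- the earlier runs hold the two phases in the same ratio of volumes as the flask asked about

- how much target there is at 6.0 h, in percent of the substrate charged
- the change that raises the amount of target at 6.0 h, in percent of the substrate charged most ("none" if none brings more than 2 percentage points) (Wednesday's / Thursday's / none)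
- amount of target at 6.0 h, in percent of the substrate charged, after Thursday's

My quantity is the fall constant, the logarithm of the ratio of two readings past the peak divided by the time between them. In the south-east run, the nearest to the flask, the readings at 3.00 h and 5.00 h give 0.193 /h. Carrying its last reading of 5.1% on to 6.0 h at that constant, I commit to 4.21% for the flask. The asked time lies later than the highest south-east reading at 1.50 h, so I take the flask to be on its falling side by then, and I expect neither change to gain 2 percentage points.

The forecast says “It then peaks and falls, so it is an intermediate that is over-consumed”, and it gives 5.2%, higher than my figure, with none as the best change and 2.7% after Thursday's.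

The flask gives 3.95%, and the best change is none: Wednesday's moves it by −0.27 points, Thursday's by −0.89 points, to 3.06%.

    reagent in the reaction phase ⇌ reagent in the second phase, rate k1*([reagent in the reaction phase] - [reagent in the second phase]/K1) per volume of the first phase (partition coefficient = 1.20, kL = 0.00730 /min)
    substrate + reagent in the reaction phase → target (k = 0.0130 /M/min)
    reagent in the reaction phase + target → over-reacted product (k = 0.0110 /M/min)
    reagent in the reaction phase + protic impurity → quenched reagent (k = 0.0140 /M/min)
    2 substrate → self-condensation product (k = 0.00470 /M/min)
    target → over-reaction product (k = 0.0120 /min)

By its conversion into over-reaction product alone, target has a half-life of 0.96 h, shorter than the asked time, while the flask's own fall constant from 3.00 h to 6.0 h is 0.236 /h, a half-time of 2.94 h. Carried on to 15 h, that constant gives 0.472%, and the same flask read then holds 0.474%.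

Readings and results were computed with constants of no real substance; scatter was added.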